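Numbering and enabling feature: guaiane numbers are used, plain for the acetate half (unit A) and primed for the peroxide half (unit B). In the norbornene core (C1, C2, C3, C4=C5, C1', C2') the only one-atom bridge is the oxygenated C2 between quaternary C1 and C3-H. Putting one extra carbon, C2a, back between C2 and C1 turns this bridge into the 1,2-dicarbonyl bridge of a bicyclo[2.2.2]octene. Its ring C1-C5-C4-C3-C2-C2a is a dearomatised 2-methoxyphenol that reacts as the diene C1=C5-C4=C3.
Cuts, in retrosynthetic order: O-C8'/O-C11' with the C8' oxygen; C2-O; C2-C1 (Wolff retron, restores C2a); C4'=C5' (aldol); C1-C2' and C3-C1' (Diels-Alder); C5-C6 (Friedel-Crafts) in unit A; C6' (one-carbon ring enlargement) and C1'-C2' (alkylation) in unit B.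
Forward order, unit A: arene, then lactone, then the seven-membered ring, then the dienone ketal. Unit B: six-membered ring of pulegone, then seven-membered ring, then furan, then ene-dione. The cycloaddition builds the bicyclo[2.2.2]octene, the aldol closes the cyclopentenone, the Wolff step shrinks the core to the norbornene, and the dioxolane comes last.
The dienophile is an (E)-ene-dione, not a cyclopentadienone. The extra C5' ketone activates the trisubstituted alkene. The E geometry lets the propionyl group go endo while C5' lies toward the two-carbon bridge, which is the later exo face. The C5' ketone then becomes C5' of the C4'=C5' alkene.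
Unit B is carried as the robust 8'-deoxy linear dienone through the photochemical and radical steps and is oxidised only at the end.
Stereochemistry: C10 comes from a ligand-controlled CuH reduction, C10' from (R)-pulegone, and C7 from equilibration. C1, C3 and C1' come from cycloaddition anti to both secondary methyl groups, and C2' from epimerisation into the cis-fused ring. C2 comes from radical capture on the alkene face and C8' from reversible hemiketalisation.

Key step: step 19

Assumption 1: (R)-DTBM-SEGPHOS is taken to give (S)-4. If the sense of induction is the reverse, the equally available (S)-ligand is used.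
Assumption 2: the C7 epimer with isopropyl cis to the C10 methyl and the (8'R) peroxyhemiketal are taken to be the thermodynamically preferred forms, since both centres can equilibrate.

Step 1
Reactants: 1 creosol; 2 ethyl acetoacetate
Product: 3 8-methoxy-4,6-dimethylcoumarin
Conditions: MeSO3H (neat), 0 °C to rt
Reagents that add atoms: none
Why: Pechmann condensation: under acid the keto group of 2 attacks the only free position ortho to the phenol OH (future C1) and the ester lactonises, which attaches C10, C14, C9 and C8 in one operation and creates no stereocentre.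

Step 2
Reactants: 3 8-methoxy-4,6-dimethylcoumarin
Product: 4 (S)-8-methoxy-4,6-dimethylchroman-2-one
Conditions: Cu(OAc)2·H2O (2 mol %), (R)-DTBM-SEGPHOS (2 mol %), (EtO)2MeSiH, t-BuOH, toluene, 0 °C to rt
Reagents that add atoms: none
Why: Ligand-controlled copper hydride conjugate reduction of a β,β-disubstituted unsaturated lactone: hydride is delivered to one face of C10 inside the chiral bisphosphine pocket, which sets (S)-C10, and t-BuOH protonates the copper enolate so that the lactone carbonyl is left alone.

Step 3
Reactants: 4 (S)-8-methoxy-4,6-dimethylchroman-2-one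
Product: 5 (S)-3-(2-hydroxy-3-methoxy-5-methylphenyl)-N-methoxy-N-methylbutanamide
Conditions: MeNH(OMe)·HCl, i-PrMgCl, THF, -20 °C to 0 °C
Reagents that add atoms: N,O-dimethylhydroxylamine hydrochloride, CNOC.Cl
Why: Weinreb aminolysis of the aryl ester-type lactone by the magnesium amide, driven by release of the phenoxide; C10 is not acidic under these conditions and keeps its configuration.

Step 4
Reactants: 5 (S)-3-(2-hydroxy-3-methoxy-5-methylphenyl)-N-methoxy-N-methylbutanamide; 6 2-bromo-3-methylbut-1-ene
Product: 7 (S)-6-(2-hydroxy-3-methoxy-5-methylphenyl)-2-methyl-3-methylideneheptan-4-one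
Conditions: 6, Mg, THF, reflux; then 5, 0 °C; aq NH4Cl
Reagents that add atoms: none
Why: Weinreb ketone synthesis: one equivalent of the alkenyl Grignard reagent deprotonates the phenol, a second adds to the amide, and the chelated tetrahedral adduct survives until work-up, so the α-isopropyl vinyl ketone (C6, C7, C11 to C13) forms without over-addition.

Step 5
Reactants: 7 (S)-6-(2-hydroxy-3-methoxy-5-methylphenyl)-2-methyl-3-methylideneheptan-4-one
Product: 8 aryl acetate of 7
Conditions: Ac2O, pyridine, DMAP (cat.), CH2Cl2, rt
Reagents that add atoms: acetic anhydride, CC(=O)OC(C)=O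
Why: DMAP-catalysed O-acetylation, which prevents hemiketal and chromene formation between the phenol and the C8 ketone in the acidic ring closure that follows.

Step 6
Reactants: 8 aryl acetate of 7
Product: 9 benzosuberone acetate (7R,10S)
Conditions: TfOH (20 mol %), CH2Cl2 (0.01 M), -20 °C to 0 °C
Reagents that add atoms: none
Why: Intramolecular Friedel-Crafts conjugate alkylation (7-endo-trig) of the protonated vinyl ketone: C5 is the only ring position the tether can reach and is activated by the para methoxy and two ortho alkyl groups, and ketonisation of the enol under these equilibrating conditions should favour the C7 epimer with the isopropyl group pseudo-equatorial and cis to the pseudo-axial C10 methyl.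

Step 7
Reactants: 9 benzosuberone acetate (7R,10S)
Product: 10 benzosuberone phenol (7R,10S)
Conditions: K2CO3, MeOH, rt
Reagents that add atoms: none
Why: Base-catalysed transesterification frees the phenol, and the same medium equilibrates the enolisable C7 to the cis (7R,10S) isomer, the C10 methyl being held pseudo-axial by peri strain against the phenolic oxygen.

Step 8
Reactants: 10 benzosuberone phenol (7R,10S)
Product: 11 dimethoxy dienone (masked ortho-benzoquinone)
Conditions: PhI(OAc)2, MeOH, 0 °C
Reagents that add atoms: methanol, CO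
Why: Oxidative dearomatisation of a 2-methoxyphenol by a diacetoxyiodoarene: methanol captures the activated ring at the methoxy-bearing carbon C2 to give the 6,6-dimethoxycyclohexa-2,4-dienone, and the three alkyl groups on the diene suppress its self-dimerisation.

Step 9
Reactants: 12 (R)-(+)-pulegone
Product: 13 triethylsilyl enol ether of menthone (C5'=C7')
Conditions: Et3SiH, RhCl(PPh3)3 (0.5 mol %), toluene, 50 °C
Reagents that add atoms: triethylsilane, CC[SiH](CC)CC
Why: Rhodium-catalysed 1,4-hydrosilylation of an s-cis enone places hydrogen on C11' and silicon on oxygen, which gives the tetrasubstituted silyl enol ether as a single regioisomer; C10' is untouched.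

Step 10
Reactants: 13 triethylsilyl enol ether of menthone (C5'=C7')
Product: 14 siloxycyclopropane
Conditions: Et2Zn, CH2I2, CH2Cl2, 0 °C to rt
Reagents that add atoms: diiodomethane, ICI
Why: Simmons-Smith cyclopropanation (Furukawa variant) of the electron-rich enol ether introduces C6'; the fusion is necessarily cis, addition anti to the remote methyl is drawn, and the facial outcome is irrelevant because both new stereocentres vanish in step 11.

Step 11
Reactants: 14 siloxycyclopropane
Product: 16 (R)-3-isopropyl-6-methylcyclohept-2-en-1-one, via chloro ketone 15 (not isolated)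
Conditions: FeCl3, DMF, 0 °C to rt; then NaOAc, MeOH, reflux
Reagents that add atoms: none
Why: Oxidative ring enlargement of a siloxycyclopropane with FeCl3 (Ito-Saegusa type): one-electron oxidation cleaves the internal C5'-C7' bond, the tertiary C7' radical takes up chlorine, and acetate-induced dehydrochlorination gives the conjugated cycloheptenone with C6' inserted.

Step 12
Reactants: 16 (R)-3-isopropyl-6-methylcyclohept-2-en-1-one; 17 1-bromobut-2-yne
Product: 18 (6R,7S)-7-(but-2-yn-1-yl)-3-isopropyl-6-methylcyclohept-2-en-1-one
Conditions: LiN(i-Pr)2, THF, -78 °C; then 17, DMPU, -78 °C to -20 °C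
Reagents that add atoms: none
Why: Kinetic cross-conjugated lithium enolate formation at the α' carbon C1' and SN2 alkylation by a reactive propargylic bromide; the electrophile should enter trans to the adjacent C10' methyl, and this stereocentre is erased again in step 13.

Step 13
Reactants: 18 (6R,7S)-7-(but-2-yn-1-yl)-3-isopropyl-6-methylcyclohept-2-en-1-one
Product: 19 (4R)-2-ethyl-7-isopropyl-4-methyl-5,6-dihydro-4H-cyclohepta[b]furan
Conditions: Ph3PAuCl (5 mol %), AgOTf (5 mol %), p-TsOH·H2O (10 mol %), toluene, 60 °C
Reagents that add atoms: none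
Why: Gold-catalysed cycloisomerisation of an alk-4-yn-1-one: 5-exo-dig attack of the C5' carbonyl oxygen on the activated alkyne, loss of the C1' proton and acid-catalysed migration of the exocyclic double bond give the 2-ethylfuran, which stores the ene-dione at the right oxidation level.

Step 14
Reactants: 19 (4R)-2-ethyl-7-isopropyl-4-methyl-5,6-dihydro-4H-cyclohepta[b]furan
Product: 21 (6R,7E)-3-isopropyl-6-methyl-7-(2-oxobutylidene)cyclohept-2-en-1-one, via (Z)-ene-dione 20 (not isolated)
Conditions: mCPBA, CH2Cl2, 0 °C; then I2 (5 mol %), rt, ambient light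
Reagents that add atoms: 3-chloroperbenzoic acid, OOC(=O)c1cccc(Cl)c1
Why: Oxidative ring opening of a trialkylfuran, the most electron-rich π system present, by a peracid gives the (Z)-ene-dione, and iodine-catalysed Z to E isomerisation relieves the repulsion between the two cis acyl groups, which puts the propionyl group cis to C10'.

Step 15
Reactants: 11 dimethoxy dienone (masked ortho-benzoquinone); 21 (6R,7E)-3-isopropyl-6-methyl-7-(2-oxobutylidene)cyclohept-2-en-1-one
Product: 22 Diels-Alder adduct (bicyclo[2.2.2]octenone ketal; propionyl on C2' syn to C4=C5)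
Conditions: toluene, BHT (cat.), 110 °C, sealed tube
Reagents that add atoms: none
Why: Intermolecular Diels-Alder reaction of a masked ortho-benzoquinone with a doubly activated alkene: unsubstituted C2' bonds to the substituted terminus C1 and substituted C1' to C3-H (no vicinal quaternary pair), the propionyl group and C10' lie endo under C4-C5 while the flat C5' ketone and H point toward the ketal, and each partner reacts on the face anti to its pseudo-axial secondary methyl, which sets C1, C3, C1' and, provisionally, C2'.

Step 16
Reactants: 22 Diels-Alder adduct (bicyclo[2.2.2]octenone ketal; propionyl on C2' syn to C4=C5)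
Product: 24 pentacyclic dienone ketal, via C2' epimer 23 (not isolated)
Conditions: KOH, MeOH, 50 °C, Ar
Reagents that add atoms: none
Why: Base-mediated epimerisation followed by intramolecular aldol condensation of a 1,4-diketone: enolisation toward C2' moves the propionyl group to the face of the C5' ketone, the C4' enolate closes the strain-free cis-fused five-membered ring (5-exo-trig on C5'=O, far better aligned than attack on C2a=O), and loss of water to the conjugated dienone makes the sequence irreversible, which fixes C2'.

Step 17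
Reactants: 24 pentacyclic dienone ketal
Product: 25 pentacyclic 1,2-diketone
Conditions: TFA/H2O (4:1), 40 °C
Reagents that add atoms: water, O
Why: Acid-catalysed ketal hydrolysis, slow for an α-keto ketal and therefore run in strong aqueous acid; ketone, dienone and tetrasubstituted alkene carry no acid-labile function and C7 is already at equilibrium.

Step 18
Reactants: 25 pentacyclic 1,2-diketone
Product: 27 α-diazo ketone (diazo at C2; carbonyl at C2a), via C2 tosylhydrazone 26 (not isolated)
Conditions: TsNHNH2 (1.0 equiv), THF, 0 °C to rt; then Et3N, CH2Cl2, rt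
Reagents that add atoms: 4-methylbenzenesulfonohydrazide, Cc1ccc(cc1)S(=O)(=O)NN
Why: Condensation of the strained, most electrophilic 1,2-diketone with one equivalent of tosylhydrazide takes place at C2, next to the CH bridgehead C3 and not next to quaternary C1, and base-induced loss of sulfinate (Bamford-Stevens-type elimination) gives the α-diazo ketone.

Step 19
Reactants: 27 α-diazo ketone (diazo at C2; carbonyl at C2a)
Product: 29 norbornene C2 methyl ester, via C2 ketene 28 (not isolated)
Conditions: hν (405 nm LED), MeOH, rt, N2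
Reagents that add atoms: methanol, CO
Why: Excitation of the diazo n-π* band expels N2 from the ring-locked s-cis diazo ketone and, in concert, C1, which lies anti to the leaving N2, shifts with retention from C2a to C2 (Wolff rearrangement), so the C2-C2a bridge becomes the single atom C2 carrying an exocyclic ketene that methanol traps. The closest known reaction type is the photochemical Wolff ring contraction of bicyclic 2-diazo ketones such as 3-diazobicyclo[2.2.2]octan-2-ones and diazocamphor to 7-substituted norbornanes and related acids. The new five-membered ring C1-C2-C3-C4=C5 arises by a 1,2-shift inside an existing six-membered ring (contraction six to five), not by an end-to-end cyclisation, so no exo or endo closure mode applies. The new stereocentre C2 is set when the ester enol is protonated: the face toward C1'-C2' is roofed by the exo cyclopentenone, so the proton arrives from the C4=C5 side and the ester ends over the saturated bridge, and the epimer would serve equally because C2 is planarised in step 21. Which bond migrates is fixed by the diazo position, and the regioisomeric diazo ketone would collapse to the same ketene. The step needs chemoselective excitation, which is secured because the dienone, the β,γ-unsaturated ketone and the saturated ketone do not absorb at 405 nm.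

Step 20
Reactants: 29 norbornene C2 methyl ester
Product: 30 norbornene C2 carboxylic acid
Conditions: LiI, EtOAc, reflux; then 1 M HCl
Reagents that add atoms: none
Why: SN2 dealkylation of the methyl ester by iodide attacks the unhindered O-methyl carbon, so the crowded acyl carbon, the C2 configuration, the dienone and C7 are not disturbed.

Step 21
Reactants: 30 norbornene C2 carboxylic acid
Product: 33 C2 alcohol (OH syn to C4=C5), via Barton ester 31 (not isolated), via C2 hydroperoxide 32 (not isolated)
Conditions: 1-hydroxypyridine-2(1H)-thione, DCC, CH2Cl2, 0 °C, dark; then O2, t-BuSH, toluene, hν (tungsten lamp), 0 °C; then P(OMe)3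
Reagents that add atoms: dioxygen, O=O
Why: Barton decarboxylative oxygenation: the thiohydroxamate ester fragments in a thiyl radical chain to the C2 radical, which O2 captures from the open C4=C5 side because the other face is roofed by the exo cyclopentenone, and phosphite reduction of the hydroperoxide gives the (2R) alcohol.

Step 22
Reactants: 33 C2 alcohol (OH syn to C4=C5)
Product: 34 C2 acetate (8'-deoxy dienone)
Conditions: Ac2O, DMAP, pyridine, rt
Reagents that add atoms: acetic anhydride, CC(=O)OC(C)=O
Why: DMAP-catalysed acetylation of the only hydroxyl group; no stereocentre is touched.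

Step 23
Reactants: 34 C2 acetate (8'-deoxy dienone)
Product: 38 CNP0361479.4 (target), via C8' hydroperoxide 35 (not isolated), via dienedione 36 (not isolated), via C11' hydroperoxide 37 (not isolated)
Conditions: DBU, O2 (1 atm), MeCN, rt
Reagents that add atoms: dioxygen, O=O
Why: Proposed new method: DBU should remove the vinylogous ε proton at C8' of the linear dienone, triplet O2 adds at C8' of the trienolate, and base-induced Kornblum-DeLaMare dehydration of the secondary hydroperoxide gives the C8' ketone; the only vinylogous proton then left is C11'-H, whose removal and oxygenation at C11' restore the dienone, and the tertiary hydroperoxide adds reversibly to the neighbouring C8' ketone so that C8' settles as the more stable (8'R) peroxyhemiketal; first attack at C11' would converge on the same product; the closest known reaction types are the base-mediated aerobic γ-oxidation of enones to ene-diones (isophorone to ketoisophorone) and the closure of β-hydroperoxy ketones to 1,2-dioxolan-3-ols.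

Compound list
1 | creosol (2-methoxy-4-methylphenol) | Cc1ccc(O)c(OC)c1 | starting material
2 | ethyl acetoacetate | CCOC(=O)CC(C)=O | starting material
3 | 8-methoxy-4,6-dimethyl-2H-chromen-2-one | O=C1C=C(C)c2cc(C)cc(OC)c2O1 | intermediate
4 | (4S)-8-methoxy-4,6-dimethylchroman-2-one | O=C1C[C@H](C)c2cc(C)cc(OC)c2O1 | intermediate
5 | (3S)-3-(2-hydroxy-3-methoxy-5-methylphenyl)-N-methoxy-N-methylbutanamide | CON(C)C(=O)C[C@H](C)c1cc(C)cc(OC)c1O | intermediate
6 | 2-bromo-3-methylbut-1-ene | C=C(Br)C(C)C | starting material
7 | (6S)-6-(2-hydroxy-3-methoxy-5-methylphenyl)-2-methyl-3-methylideneheptan-4-one | C=C(C(C)C)C(=O)C[C@H](C)c1cc(C)cc(OC)c1O | intermediate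
8 | 2-methoxy-4-methyl-6-[(2S)-6-methyl-5-methylidene-4-oxoheptan-2-yl]phenyl acetate | C=C(C(C)C)C(=O)C[C@H](C)c1cc(C)cc(OC)c1OC(C)=O | intermediate
9 | (5S,8R)-3-methoxy-1,5-dimethyl-7-oxo-8-(propan-2-yl)-6,7,8,9-tetrahydro-5H-benzo[7]annulen-4-yl acetate (guaiane 10S,7R; methyl and isopropyl cis) | COc1cc(C)c2C[C@H](C(C)C)C(=O)C[C@H](C)c2c1OC(C)=O | intermediate
10 | (5S,8R)-4-hydroxy-3-methoxy-1,5-dimethyl-8-(propan-2-yl)-5,6,8,9-tetrahydro-7H-benzo[7]annulen-7-one | COc1cc(C)c2C[C@H](C(C)C)C(=O)C[C@H](C)c2c1O | intermediate
11 | (5S,8R)-3,3-dimethoxy-1,5-dimethyl-8-(propan-2-yl)-5,6,8,9-tetrahydro-3H-benzo[7]annulene-4,7-dione (C2a=O, C2 ketal, diene C1=C5-C4=C3) | O=C1C(OC)(OC)C=C(C)C2=C1[C@@H](C)CC(=O)[C@@H](C(C)C)C2 | intermediate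
12 | (R)-(+)-pulegone | C[C@@H]1CCC(=C(C)C)C(=O)C1 | starting material
13 | triethyl{[(5R)-5-methyl-2-(propan-2-yl)cyclohex-1-en-1-yl]oxy}silane | CC[Si](CC)(CC)OC1=C(C(C)C)CC[C@@H](C)C1 | intermediate
14 | (3R)-6-isopropyl-3-methyl-1-(triethylsilyloxy)bicyclo[4.1.0]heptane, cis-fused, CH2 drawn anti to the methyl (the syn isomer reacts alike) | CC[Si](CC)(CC)O[C@@]12C[C@]1(C(C)C)CC[C@@H](C)C2 | intermediate
15 | (6R)-3-chloro-3-isopropyl-6-methylcycloheptan-1-one, drawn as one C3 epimer | O=C1C[C@@](Cl)(C(C)C)CC[C@@H](C)C1 | intermediate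
16 | (6R)-3-isopropyl-6-methylcyclohept-2-en-1-one | O=C1C=C(C(C)C)CC[C@@H](C)C1 | intermediate
17 | 1-bromobut-2-yne | CC#CCBr | starting material
18 | (6R,7S)-7-(but-2-yn-1-yl)-3-isopropyl-6-methylcyclohept-2-en-1-one (side chain trans to methyl) | O=C1C=C(C(C)C)CC[C@@H](C)[C@@H]1CC#CC | intermediate
19 | (4R)-2-ethyl-7-isopropyl-4-methyl-5,6-dihydro-4H-cyclohepta[b]furan | CCc1cc2c(o1)C=C(C(C)C)CC[C@H]2C | intermediate
20 | (6R,7Z)-3-isopropyl-6-methyl-7-(2-oxobutylidene)cyclohept-2-en-1-one | CCC(=O)/C=C1\C(=O)C=C(C(C)C)CC[C@H]1C | intermediate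
21 | (6R,7E)-3-isopropyl-6-methyl-7-(2-oxobutylidene)cyclohept-2-en-1-one | CCC(=O)/C=C1/C(=O)C=C(C(C)C)CC[C@H]1C | intermediate
22 | Diels-Alder adduct: bicyclo[2.2.2]oct-5-en-2-one (C2a=O, C2(OMe)2, C4=C5) fused at C1-C5 to the unit A cycloheptanone and spiro at C1' to the unit B cycloheptenone; C5'=O and H-2' syn to the ketal bridge, C10' and propionyl syn to C4=C5 | O=C1C(OC)(OC)[C@@H]2C(C)=C3C[C@H](C(C)C)C(=O)C[C@H](C)[C@@]31[C@@H](C(=O)CC)[C@]21C(=O)C=C(C(C)C)CC[C@H]1C | intermediate
23 | C2' epimer of 22 (propionyl syn to the ketal bridge, cis to C5'=O) | O=C1C(OC)(OC)[C@@H]2C(C)=C3C[C@H](C(C)C)C(=O)C[C@H](C)[C@@]31[C@H](C(=O)CC)[C@]21C(=O)C=C(C(C)C)CC[C@H]1C | intermediate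
24 | pentacyclic dienone ketal: cyclopentenone C1'-C2'-C3'(=O)-C4'(Me)=C5' cis-fused on the face of the ketal bridge, C6'=C7'(i-Pr), C8'H2 | O=C1C(OC)(OC)[C@@H]2C(C)=C3C[C@H](C(C)C)C(=O)C[C@H](C)[C@@]31[C@@H]1C(=O)C(C)=C3C=C(C(C)C)CC[C@@H](C)[C@]312 | intermediate
25 | pentacyclic bicyclo[2.2.2]octene-2,3-dione (C2=O, C2a=O), rest as 24 | O=C1C(=O)[C@@H]2C(C)=C3C[C@H](C(C)C)C(=O)C[C@H](C)[C@@]31[C@@H]1C(=O)C(C)=C3C=C(C(C)C)CC[C@@H](C)[C@]312 | intermediate
26 | C2 monotosylhydrazone of 25 (NH turned toward C2a=O) | O=C1/C(=N\NS(=O)(=O)c4ccc(C)cc4)[C@@H]2C(C)=C3C[C@H](C(C)C)C(=O)C[C@H](C)[C@@]31[C@@H]1C(=O)C(C)=C3C=C(C(C)C)CC[C@@H](C)[C@]312 | intermediate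
27 | bicyclo[2.2.2]octenone α-diazo ketone (diazo at C2 next to C3, carbonyl C2a next to C1) | O=C1C(=[N+]=[N-])[C@@H]2C(C)=C3C[C@H](C(C)C)C(=O)C[C@H](C)[C@@]31[C@@H]1C(=O)C(C)=C3C=C(C(C)C)CC[C@@H](C)[C@]312 | intermediate
28 | norbornene with exocyclic ketene at C2 | O=C=C1[C@@H]2C(C)=C3C[C@H](C(C)C)C(=O)C[C@H](C)[C@@]31[C@@H]1C(=O)C(C)=C3C=C(C(C)C)CC[C@@H](C)[C@]312 | intermediate
29 | norbornene C2 methyl ester (ester over the C1'-C2' bridge, H-2 syn to C4=C5) | COC(=O)[C@H]1[C@@H]2C(C)=C3C[C@H](C(C)C)C(=O)C[C@H](C)[C@@]31[C@@H]1C(=O)C(C)=C3C=C(C(C)C)CC[C@@H](C)[C@]312 | intermediate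
30 | norbornene C2 carboxylic acid, configuration as 29 | OC(=O)[C@H]1[C@@H]2C(C)=C3C[C@H](C(C)C)C(=O)C[C@H](C)[C@@]31[C@@H]1C(=O)C(C)=C3C=C(C(C)C)CC[C@@H](C)[C@]312 | intermediate
31 | 2-thioxopyridin-1(2H)-yl ester of 30 | O=C(ON4C=CC=CC4=S)[C@H]1[C@@H]2C(C)=C3C[C@H](C(C)C)C(=O)C[C@H](C)[C@@]31[C@@H]1C(=O)C(C)=C3C=C(C(C)C)CC[C@@H](C)[C@]312 | intermediate
32 | C2 hydroperoxide (OOH syn to C4=C5) | OO[C@@H]1[C@@H]2C(C)=C3C[C@H](C(C)C)C(=O)C[C@H](C)[C@@]31[C@@H]1C(=O)C(C)=C3C=C(C(C)C)CC[C@@H](C)[C@]312 | intermediate
33 | C2 alcohol (OH syn to C4=C5) | O[C@@H]1[C@@H]2C(C)=C3C[C@H](C(C)C)C(=O)C[C@H](C)[C@@]31[C@@H]1C(=O)C(C)=C3C=C(C(C)C)CC[C@@H](C)[C@]312 | intermediate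
34 | C2 acetate with 8'-deoxy linear dienone in unit B | CC(=O)O[C@@H]1[C@@H]2C(C)=C3C[C@H](C(C)C)C(=O)C[C@H](C)[C@@]31[C@@H]1C(=O)C(C)=C3C=C(C(C)C)CC[C@@H](C)[C@]312 | intermediate
35 | C8' hydroperoxide of 34, drawn as one C8' epimer | CC(=O)O[C@@H]1[C@@H]2C(C)=C3C[C@H](C(C)C)C(=O)C[C@H](C)[C@@]31[C@@H]1C(=O)C(C)=C3C=C(C(C)C)[C@H](OO)C[C@@H](C)[C@]312 | intermediate
36 | dienedione (C3'=O, C4'=C5', C6'=C7'(i-Pr), C8'=O) | CC(=O)O[C@@H]1[C@@H]2C(C)=C3C[C@H](C(C)C)C(=O)C[C@H](C)[C@@]31[C@@H]1C(=O)C(C)=C3C=C(C(C)C)C(=O)C[C@@H](C)[C@]312 | intermediate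
37 | C11' hydroperoxide of 36 (open form) | CC(=O)O[C@@H]1[C@@H]2C(C)=C3C[C@H](C(C)C)C(=O)C[C@H](C)[C@@]31[C@@H]1C(=O)C(C)=C3C=C(C(C)(C)OO)C(=O)C[C@@H](C)[C@]312 | intermediate
38 | CNP0361479.4, (1R,2R,3R,7R,10S,1'R,2'R,8'R,10'R) in the numbering used here | CC(=O)O[C@@H]1[C@@H]2C(C)=C3C[C@H](C(C)C)C(=O)C[C@H](C)[C@@]31[C@@H]1C(=O)C(C)=C3C=C4C(C)(C)OO[C@]4(O)C[C@@H](C)[C@]312 | target

Total step count: 23. Longest linear sequence: 17 (steps 1 to 8, then 15 to 23). The unit B branch (steps 9 to 14) joins at step 15.

Steps most likely to fail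

Step 23. Oxygenation may occur at the wrong acidic site (C9' or C7). The sequence may also stall at a hydroperoxide, or the base may erode the acetate. The fallback sets out from 34 and comes back at 38, using known reaction types one at a time.
- Soft enolisation with TBSOTf/Et3N should give the trienol silyl ether F1.
- Rubottom-type oxidation of its distal double bond with dimethyldioxirane should give the 8'-hydroxy dienone F2.
- Dess-Martin periodinane takes F2 to dienedione 36, now isolated.
- Equilibration with DBU under argon gives access to its deconjugated isopropylidene tautomer F3.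
- Dye-sensitised photo-oxygenation (O2, tetraphenylporphyrin, hν, CH2Cl2) is a Schenck ene reaction with the geminal selectivity of enones. It abstracts H-6', places oxygen on C11' and gives 37, which closes to 38.

Step 15. The cycloaddition between two trisubstituted partners may be sluggish. The methoxy group on the reacting face of the ketal may push the C5' ketone into the endo position. Facial selectivity on either partner may also be poor. The fallback sets out from 10 and 21 and comes back at 25. It replaces the ketal diene by the flat, unmasked quinone, so the sp3 ketal carbon no longer blocks the quadrant needed by C5'=O, and step 17 is bypassed.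
- BBr3 demethylation of 10 gives the catechol F4.
- Ag2O in CH2Cl2 oxidises it to the ortho-quinone F5, which is generated in the presence of 21.
- F5 adds as a carbodiene to give the bicyclooctenedione adduct F6.
- Acid-catalysed epimerisation and aldol condensation (p-TsOH, toluene, reflux) close the cyclopentenone and deliver 25.

Step 6. The cationic 7-endo closure may lose out to oligomerisation of the vinyl ketone or to acetate cleavage followed by chromene formation. The fallback sets out from 8 and comes back at 9, and it changes the bond-forming mode from cationic to radical.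
- NBS in MeCN brominates the arene para to the methoxy group to give the aryl bromide F7.
- Slow addition of Bu3SnH/AIBN in refluxing toluene generates the C5 aryl radical.
- This radical adds 7-endo to the unsubstituted β carbon C6 of the enone, because the 6-exo mode would have to attack the isopropyl-bearing α carbon.

Further compounds
F1 | step 23 | trienol tert-butyldimethylsilyl ether of 34 (C3'(OTBS)=C4', C5'=C6', C7'=C8') | CC(=O)O[C@@H]1[C@@H]2C(C)=C3C[C@H](C(C)C)C(=O)C[C@H](C)[C@@]31[C@@H]1C(O[Si](C)(C)C(C)(C)C)=C(C)C3=CC(C(C)C)=CC[C@@H](C)[C@]312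
F2 | step 23 | 8'-hydroxy dienone, drawn as one C8' epimer | CC(=O)O[C@@H]1[C@@H]2C(C)=C3C[C@H](C(C)C)C(=O)C[C@H](C)[C@@]31[C@@H]1C(=O)C(C)=C3C=C(C(C)C)[C@H](O)C[C@@H](C)[C@]312
F3 | step 23 | isopropylidene tautomer of 36 (C6'H2, C7'=C11', C8'=O) | CC(=O)O[C@@H]1[C@@H]2C(C)=C3C[C@H](C(C)C)C(=O)C[C@H](C)[C@@]31[C@@H]1C(=O)C(C)=C3CC(=C(C)C)C(=O)C[C@@H](C)[C@]312
F4 | step 15 | (5S,8R)-3,4-dihydroxy-1,5-dimethyl-8-(propan-2-yl)-5,6,8,9-tetrahydro-7H-benzo[7]annulen-7-one | Oc1cc(C)c2C[C@H](C(C)C)C(=O)C[C@H](C)c2c1O
F5 | step 15 | (5S,8R)-1,5-dimethyl-8-(propan-2-yl)-5,6,8,9-tetrahydro-3H-benzo[7]annulene-3,4,7-trione (ortho-quinone) | O=C1C(=O)C=C(C)C2=C1[C@@H](C)CC(=O)[C@@H](C(C)C)C2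
F6 | step 15 | bicyclo[2.2.2]octene-2,3-dione adduct, substituents arranged as in 22 | O=C1C(=O)[C@@H]2C(C)=C3C[C@H](C(C)C)C(=O)C[C@H](C)[C@@]31[C@@H](C(=O)CC)[C@]21C(=O)C=C(C(C)C)CC[C@H]1C
F7 | step 6 | 3-bromo-6-methoxy-4-methyl-2-[(2S)-6-methyl-5-methylidene-4-oxoheptan-2-yl]phenyl acetate | C=C(C(C)C)C(=O)C[C@H](C)c1c(Br)c(C)cc(OC)c1OC(C)=O
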